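The depside is cut at its aryl ester into a protected formyl resorcylic acid (ring A, from atraric acid) and the ring B phenol. Everything rests on building ring B by a thermal cyclobutenone–siloxyalkyne benzannulation: 2,3-dimethylcyclobut-2-en-1-one and 1-(triisopropylsilyloxy)propyne form C2–C3, C4–C5 and C1–C2 of ring B in one operation. The step exploits the fully substituted resorcinol pattern of ring B: it delivers O–C2 as a free hydroxyl and O–C4 as a silyl ether, sets the methyls at C3, C5 and C6, and leaves C1 as the only C–H, which then takes the ester carbon.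

Key step: step 4

Remarks on the chemistry:
- Ring B is numbered from the carbon bearing CO2Me (OMe at C2, acyloxy at C4). Ring A is numbered from its carboxyl carbon (OH at C2 and C4, Me at C3 and C6, CHO at C5).
- Atraric acid has hydrogen at C5 of ring A, whereas the target has a formyl group there. The formyl group is therefore introduced on atraric acid (step 9), and the methyl ester is cleaved (step 11) before the coupling.
- Ring A is protected as allyl ethers because they survive acyl chloride formation and leave under neutral conditions.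
- The target has no stereocenter. Intermediate 11 is racemic and its stereocenter disappears within step 4.

**Step 1**
Reactants: 1 but-2-yne; 2 trichloroacetyl chloride
Product: 4 4,4-dichloro-2,3-dimethylcyclobut-2-en-1-one, via dichloroketene 3 (not isolated)
Conditions: Zn–Cu couple, POCl3, Et2O, 25–35 °C (excess 1, cold condenser)
Reagents that add atoms: none
Why: Zinc dechlorinates 2 to dichloroketene 3, which undergoes the thermal ketene–alkyne [2+2] cycloaddition with the electron-rich internal alkyne, while POCl3 ties up ZnCl2 so that the cyclobutenone is not degraded.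

**Step 2**
Reactants: 4 4,4-dichloro-2,3-dimethylcyclobut-2-en-1-one
Product: 5 2,3-dimethylcyclobut-2-en-1-one
Conditions: Zn dust, AcOH, TMEDA, EtOH, 0 °C to rt
Reagents that add atoms: none
Why: Reductive dehalogenation of the alpha,alpha-dichloro ketone through zinc enolates, with TMEDA/AcOH buffering that should spare the strained enone.

**Step 3**
Reactants: 6 ethyl acetate
Product: 9 1-(triisopropylsilyloxy)prop-1-yne, via lithium 1,1-dibromoprop-1-en-2-olate 7 (not isolated), via lithium prop-1-yn-1-olate 8 (not isolated)
Conditions: CH2Br2, lithium 2,2,6,6-tetramethylpiperidide (LiTMP, 2 equiv), THF, −78 °C; n-BuLi, −78 to 0 °C; i-Pr3SiCl, −78 °C to rt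
Reagents that add atoms: dibromomethane, BrCBr; triisopropylsilyl chloride, CC(C)[Si](Cl)(C(C)C)C(C)C
Why: Kowalski ester homologation, in which LiCHBr2 adds to the ester, the dibromo enolate 7 undergoes Br/Li exchange and 1,2-methyl shift to ynolate 8, and the bulky silyl chloride traps 8 on oxygen.

**Step 4**
Reactants: 5 2,3-dimethylcyclobut-2-en-1-one; 9 1-(triisopropylsilyloxy)prop-1-yne
Product: 14 2,4,5-trimethyl-3-(triisopropylsilyloxy)phenol, via 2,3-dimethylbuta-1,3-dien-1-one 10 (not isolated), via 2,4-dimethyl-4-(prop-1-en-2-yl)-3-(triisopropylsilyloxy)cyclobut-2-en-1-one 11 (not isolated), via (3E)-2,4,5-trimethyl-3-(triisopropylsilyloxy)hexa-1,3,5-trien-1-one 12 (not isolated), via 2,4,5-trimethyl-3-(triisopropylsilyloxy)cyclohexa-2,4-dien-1-one 13 (not isolated)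
Conditions: 9 (1.3 equiv), PhMe, 80 °C, then 110 °C, sealed tube
Reagents that add atoms: none
Why: Thermal conrotatory 4π opening of 5 gives vinylketene 10, whose ketene C=C adds siloxyalkyne 9 in a [2+2] cycloaddition to give 11 (forming C2–C3 and C4–C5 of ring B); a second 4π opening gives dienylketene 12, which closes by 6π electrocyclization (forming C1–C2) to dienone 13 and tautomerizes to phenol 14. The closest known reaction type is the Danheiser benzannulation of cyclobutenones with siloxyalkynes, of which this is a direct case. Ring B, the only ring kept, closes by thermal disrotatory six-electron electrocyclization of the terminal alkene carbon onto the ketene carbon; the four-membered ring of 11 is transient. No stereocenter is set, since the quaternary carbon of racemic 11 becomes sp2 on ring opening. The step needs regioselectivity in the [2+2] event, and the polarization of 9 secures it: its methyl-bearing carbon (beta to oxygen) is the nucleophilic end and bonds to the electrophilic ketene carbonyl carbon, so that OTIPS ends up at C4 between the C3 and C5 methyls and meta to the free C2 hydroxyl. It also needs the isopropenyl group of 12 cis to the ketene, which reversible opening of 11 supplies, and aromatization then drives the sequence forward.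

**Step 5**
Reactants: 14 2,4,5-trimethyl-3-(triisopropylsilyloxy)phenol
Product: 15 2-hydroxy-3,5,6-trimethyl-4-(triisopropylsilyloxy)benzaldehyde
Conditions: MgCl2, Et3N, (CH2O)n, MeCN, reflux
Reagents that add atoms: paraformaldehyde (formaldehyde unit), C=O
Why: Casnati–Skattebøl ortho-formylation, in which the magnesium phenoxide directs formaldehyde to the only free ring position (C1 of ring B) and a second formaldehyde oxidizes the benzylic alkoxide to the aldehyde, the hindered aryl silyl ether being inert to Et3N.

**Step 6**
Reactants: 15 2-hydroxy-3,5,6-trimethyl-4-(triisopropylsilyloxy)benzaldehyde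
Product: 16 2-hydroxy-3,5,6-trimethyl-4-(triisopropylsilyloxy)benzoic acid
Conditions: NaClO2, NaH2PO4, 2-methylbut-2-ene, t-BuOH/THF/H2O, 0 °C to rt
Reagents that add atoms: sodium chlorite, [Na+].[O-]Cl=O
Why: Pinnick (Lindgren) oxidation of the aldehyde under mildly acidic conditions, where the fully substituted ring offers no site for chlorination once the alkene scavenges HOCl.

**Step 7**
Reactants: 16 2-hydroxy-3,5,6-trimethyl-4-(triisopropylsilyloxy)benzoic acid
Product: 17 methyl 2-methoxy-3,5,6-trimethyl-4-(triisopropylsilyloxy)benzoate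
Conditions: Me2SO4, K2CO3, acetone, reflux
Reagents that add atoms: dimethyl sulfate, COS(=O)(=O)OC
Why: Williamson-type double O-methylation, in which the carboxylate and then the hydrogen-bonded phenoxide are alkylated by SN2 at methyl, a process insensitive to the ortho substituents, while the silyl ether flanked by two methyls should survive K2CO3 in acetone.

**Step 8**
Reactants: 17 methyl 2-methoxy-3,5,6-trimethyl-4-(triisopropylsilyloxy)benzoate
Product: 18 methyl 4-hydroxy-2-methoxy-3,5,6-trimethylbenzoate
Conditions: Bu4NF, AcOH, THF, 0 °C to rt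
Reagents that add atoms: none
Why: Fluoride-mediated desilylation driven by Si–F bond formation releases the C4 phenol, and acetic acid buffering should leave the methyl ester and the methyl ether untouched.

**Step 9**
Reactants: 19 atraric acid (methyl 2,4-dihydroxy-3,6-dimethylbenzoate)
Product: 20 methyl 5-formyl-2,4-dihydroxy-3,6-dimethylbenzoate
Conditions: Cl2CHOMe, TiCl4, CH2Cl2, 0 °C to rt; aq. HCl
Reagents that add atoms: dichloromethyl methyl ether, COC(Cl)Cl; water, O
Why: Rieche formylation, in which the titanium phenoxide directs the chloro(methoxy)methyl cation to C5 of ring A, the only unsubstituted position (ortho to the C4 hydroxyl, para to the C2 hydroxyl), and aqueous work-up unveils the aldehyde.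

**Step 10**
Reactants: 20 methyl 5-formyl-2,4-dihydroxy-3,6-dimethylbenzoate
Product: 21 methyl 5-formyl-3,6-dimethyl-2,4-bis(prop-2-en-1-yloxy)benzoate
Conditions: allyl bromide, K2CO3, DMF, 60 °C
Reagents that add atoms: allyl bromide, C=CCBr
Why: Williamson etherification of both chelated phenols with a reactive allylic bromide in a dipolar aprotic solvent.

**Step 11**
Reactants: 21 methyl 5-formyl-3,6-dimethyl-2,4-bis(prop-2-en-1-yloxy)benzoate
Product: 22 5-formyl-3,6-dimethyl-2,4-bis(prop-2-en-1-yloxy)benzoic acid
Conditions: KOH (excess), 1,4-dioxane/H2O, 90 °C, dilute; then aq. HCl, 0 °C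
Reagents that add atoms: potassium hydroxide, [K+].[OH-]
Why: Saponification (BAc2) of the hindered methyl ester with excess hydroxide, where the aldehyde, flanked by two ortho substituents and deactivated by ortho and para alkoxy groups, should resist Cannizzaro disproportionation at high dilution.

**Step 12**
Reactants: 22 5-formyl-3,6-dimethyl-2,4-bis(prop-2-en-1-yloxy)benzoic acid; 18 methyl 4-hydroxy-2-methoxy-3,5,6-trimethylbenzoate
Product: 25 methyl 4-{[5-formyl-3,6-dimethyl-2,4-bis(prop-2-en-1-yloxy)benzoyl]oxy}-2-methoxy-3,5,6-trimethylbenzoate, via 5-formyl-3,6-dimethyl-2,4-bis(prop-2-en-1-yloxy)benzoyl chloride 23 (not isolated), via sodium 3-methoxy-4-(methoxycarbonyl)-2,5,6-trimethylphenolate 24 (not isolated)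
Conditions: 22, (COCl)2, cat. DMF, CH2Cl2, 0 °C to rt, evaporate; 18, NaH, THF, 0 °C; combine, rt to 50 °C
Reagents that add atoms: none
Why: Nucleophilic acyl substitution (Schotten–Baumann-type acylation) in which the preformed sodium phenoxide 24 attacks acyl chloride 23, an anionic nucleophile being chosen to overcome the two ortho substituents on each partner, with O-acylation the only possible outcome on the fully substituted ring.

**Step 13**
Reactants: 25 methyl 4-{[5-formyl-3,6-dimethyl-2,4-bis(prop-2-en-1-yloxy)benzoyl]oxy}-2-methoxy-3,5,6-trimethylbenzoate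
Product: 26 methyl 4-[(5-formyl-2,4-dihydroxy-3,6-dimethylbenzoyl)oxy]-2-methoxy-3,5,6-trimethylbenzoate (target)
Conditions: Pd(PPh3)4 (5 mol%), N-methylaniline, THF, rt
Reagents that add atoms: none
Why: Tsuji–Trost deallylation, in which zerovalent palladium ionizes both aryl allyl ethers (the ortho-carbonyl phenoxides are good leaving groups) and N-methylaniline traps the allyl units without touching the aldehyde, the methyl ester or the depside ester.

**Compound list**

1 | but-2-yne | CC#CC | starting material
2 | trichloroacetyl chloride | ClC(Cl)(Cl)C(Cl)=O | starting material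
3 | dichloroketene | ClC(Cl)=C=O | intermediate (not isolated)
4 | 4,4-dichloro-2,3-dimethylcyclobut-2-en-1-one | CC1=C(C)C(Cl)(Cl)C1=O | intermediate
5 | 2,3-dimethylcyclobut-2-en-1-one | CC1=C(C)C(=O)C1 | intermediate
6 | ethyl acetate | CCOC(C)=O | starting material
7 | lithium 1,1-dibromoprop-1-en-2-olate | [Li+].CC([O-])=C(Br)Br | intermediate (not isolated)
8 | lithium prop-1-yn-1-olate | [Li+].CC#C[O-] | intermediate (not isolated)
9 | 1-(triisopropylsilyloxy)prop-1-yne | CC#CO[Si](C(C)C)(C(C)C)C(C)C | intermediate
10 | 2,3-dimethylbuta-1,3-dien-1-one | CC(=C=O)C(C)=C | intermediate (not isolated)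
11 | 2,4-dimethyl-4-(prop-1-en-2-yl)-3-(triisopropylsilyloxy)cyclobut-2-en-1-one (racemic) | CC1=C(O[Si](C(C)C)(C(C)C)C(C)C)C(C)(C(C)=C)C1=O | intermediate (not isolated)
12 | (3E)-2,4,5-trimethyl-3-(triisopropylsilyloxy)hexa-1,3,5-trien-1-one | CC(=C=O)/C(O[Si](C(C)C)(C(C)C)C(C)C)=C(C)\C(C)=C | intermediate (not isolated)
13 | 2,4,5-trimethyl-3-(triisopropylsilyloxy)cyclohexa-2,4-dien-1-one | CC1=C(O[Si](C(C)C)(C(C)C)C(C)C)C(C)=C(C)CC1=O | intermediate (not isolated)
14 | 2,4,5-trimethyl-3-(triisopropylsilyloxy)phenol | Cc1cc(O)c(C)c(O[Si](C(C)C)(C(C)C)C(C)C)c1C | intermediate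
15 | 2-hydroxy-3,5,6-trimethyl-4-(triisopropylsilyloxy)benzaldehyde | O=Cc1c(O)c(C)c(O[Si](C(C)C)(C(C)C)C(C)C)c(C)c1C | intermediate
16 | 2-hydroxy-3,5,6-trimethyl-4-(triisopropylsilyloxy)benzoic acid | OC(=O)c1c(O)c(C)c(O[Si](C(C)C)(C(C)C)C(C)C)c(C)c1C | intermediate
17 | methyl 2-methoxy-3,5,6-trimethyl-4-(triisopropylsilyloxy)benzoate | COC(=O)c1c(OC)c(C)c(O[Si](C(C)C)(C(C)C)C(C)C)c(C)c1C | intermediate
18 | methyl 4-hydroxy-2-methoxy-3,5,6-trimethylbenzoate | COC(=O)c1c(OC)c(C)c(O)c(C)c1C | intermediate
19 | atraric acid (methyl 2,4-dihydroxy-3,6-dimethylbenzoate) | COC(=O)c1c(C)cc(O)c(C)c1O | starting material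
20 | methyl 5-formyl-2,4-dihydroxy-3,6-dimethylbenzoate | COC(=O)c1c(C)c(C=O)c(O)c(C)c1O | intermediate
21 | methyl 5-formyl-3,6-dimethyl-2,4-bis(prop-2-en-1-yloxy)benzoate | COC(=O)c1c(C)c(C=O)c(OCC=C)c(C)c1OCC=C | intermediate
22 | 5-formyl-3,6-dimethyl-2,4-bis(prop-2-en-1-yloxy)benzoic acid | OC(=O)c1c(C)c(C=O)c(OCC=C)c(C)c1OCC=C | intermediate
23 | 5-formyl-3,6-dimethyl-2,4-bis(prop-2-en-1-yloxy)benzoyl chloride | O=C(Cl)c1c(C)c(C=O)c(OCC=C)c(C)c1OCC=C | intermediate (not isolated)
24 | sodium 3-methoxy-4-(methoxycarbonyl)-2,5,6-trimethylphenolate | [Na+].COC(=O)c1c(OC)c(C)c([O-])c(C)c1C | intermediate (not isolated)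
25 | methyl 4-{[5-formyl-3,6-dimethyl-2,4-bis(prop-2-en-1-yloxy)benzoyl]oxy}-2-methoxy-3,5,6-trimethylbenzoate | COC(=O)c1c(C)c(C)c(OC(=O)c2c(C)c(C=O)c(OCC=C)c(C)c2OCC=C)c(C)c1OC | intermediate
26 | methyl 4-[(5-formyl-2,4-dihydroxy-3,6-dimethylbenzoyl)oxy]-2-methoxy-3,5,6-trimethylbenzoate | COC(=O)c1c(C)c(C)c(OC(=O)c2c(C)c(C=O)c(O)c(C)c2O)c(C)c1OC | target

**Step count**

Total: 13 steps. Longest linear sequence: 9 steps (steps 1, 2, 4, 5, 6, 7, 8, 12, 13).

**Steps most likely to fail**

Step 4 (key step). The cascade may stall at the four-membered adduct. The thermally generated vinylketene may also be lost to dimerization or to acylation of the phenol already formed, and the volatile cyclobutenone may escape on heating. The fallback sets out from 9 and returns at 14. It generates the same vinylketene 10 photochemically at room temperature by Wolff rearrangement in place of cyclobutenone opening. Purchased 2-methylpent-1-en-3-one F1 is deprotonated at the ethyl group (LiHMDS, THF, −78 °C) and acylated with CF3CO2CH2CF3 to give 1,1,1-trifluoro-3,5-dimethylhex-5-ene-2,4-dione F2. Without isolation, F2 is taken into detrifluoroacetylative diazo transfer (MsN3, Et3N, H2O, MeCN) to give 4-diazo-2-methylpent-1-en-3-one F3. Irradiation of F3 with 9 (254 nm, ClCH2CH2Cl, rt), then heating at 80 °C, should lead through 10, 11, 12 and 13 to 14.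

Step 12. Acyl transfer between two partners that each carry two ortho substituents may be too slow, so that the acyl chloride is hydrolysed back to the acid on work-up. The fallback sets out from 20 and returns at 26. It drops the protecting groups and forms the ester through an acylium-type mixed anhydride under acid. Dissolving 20 in cold concentrated H2SO4 should cleave the hindered methyl ester by the acylium (AAC1) pathway, and quenching on ice should give 5-formyl-2,4-dihydroxy-3,6-dimethylbenzoic acid F6. Both hydroxyls of F6 are tied up in hydrogen bonds to carbonyl groups. F6 and 18 with (CF3CO)2O in toluene at rt should condense through 5-formyl-2,4-dihydroxy-3,6-dimethylbenzoic trifluoroacetic anhydride F7 (not isolated) and give 26 directly, so that steps 10, 11 and 13 fall away.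

Step 11. Hydroxide attack on the shielded ester carbonyl is slow, and the forcing conditions it needs may consume the aldehyde by disproportionation. The fallback sets out from 21 and returns at 22. It masks the aldehyde for the hydrolysis. Treating 21 with HC(OMe)3 and cat. TsOH in MeOH should give methyl 5-(dimethoxymethyl)-3,6-dimethyl-2,4-bis(prop-2-en-1-yloxy)benzoate F4. The acetal is inert to base, so F4 can be saponified under forcing conditions (KOH, DMSO/H2O, 110 °C) to potassium 5-(dimethoxymethyl)-3,6-dimethyl-2,4-bis(prop-2-en-1-yloxy)benzoate F5 (not isolated). Acidification with dilute HCl in THF should protonate the carboxylate, hydrolyse the acetal and give 22.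

**Further compounds**

F1 | step 4 | 2-methylpent-1-en-3-one | CCC(=O)C(C)=C
F2 | step 4 | 1,1,1-trifluoro-3,5-dimethylhex-5-ene-2,4-dione | CC(C(=O)C(F)(F)F)C(=O)C(C)=C
F3 | step 4 | 4-diazo-2-methylpent-1-en-3-one | CC(=C)C(=O)C(C)=[N+]=[N-]
F4 | step 11 | methyl 5-(dimethoxymethyl)-3,6-dimethyl-2,4-bis(prop-2-en-1-yloxy)benzoate | COC(=O)c1c(C)c(C(OC)OC)c(OCC=C)c(C)c1OCC=C
F5 | step 11 | potassium 5-(dimethoxymethyl)-3,6-dimethyl-2,4-bis(prop-2-en-1-yloxy)benzoate | [K+].[O-]C(=O)c1c(C)c(C(OC)OC)c(OCC=C)c(C)c1OCC=C
F6 | step 12 | 5-formyl-2,4-dihydroxy-3,6-dimethylbenzoic acid | OC(=O)c1c(C)c(C=O)c(O)c(C)c1O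
F7 | step 12 | 5-formyl-2,4-dihydroxy-3,6-dimethylbenzoic trifluoroacetic anhydride | O=C(OC(=O)C(F)(F)F)c1c(C)c(C=O)c(O)c(C)c1O
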